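**Retrosynthetic overview**
1. The target is apigenin carrying ring D (the 2-methoxy-5-methoxycarbonylphenyl group) on C6; the last step only frees the ring B phenol from a benzyl ether.
2. Feature used: C2–C3–C4–C4a–C8a–C8–C7–C6–C5 is one continuous chain oxygenated on every second carbon (C2, C4, C8a, C7, C5), with ring D on C6. The 4-pyranone ring C can hold C2, C4 and C8a in masked form and pins O1 to C8a.
3. Key disconnection: C4a–C5 of ring A, a Dieckmann (Claisen) closure of a pyranyl beta-keto ester whose chain C8–C7–C6–C5 hangs on C8a and carries ring D on sp3 C6.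
4. The beta-keto ester is cut at C6–C7 into a pyranylacetic acid (lateral lithiation–carboxylation of the methylpyranone) and the ring D arylmalonic half-ester (copper-catalysed arylation of a malonate).
5. Ring order: ring C first (cyclodehydration of the triketone from acetylacetone dianion and the ring B benzoate), then ring A in the key step; rings B and D are bought.

Key step: step 7

Remark: flavone numbering is used for the corresponding carbons of the open precursors; tert-butyl methyl malonate replaces dimethyl malonate so that the malonic half-ester can be released by acid without touching the methyl esters; 10, 11, 13 and 14 are racemic at a labile centre and the target has no stereocentre.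

**Route**

Step 1
Reactants: 1 acetylacetone; 2 methyl 4-(benzyloxy)benzoate
Product: 4 1-[4-(benzyloxy)phenyl]hexane-1,3,5-trione, via acetylacetone dilithium dianion 3 (not isolated)
Conditions: 1 (2 equiv), LiN(i-Pr)2 (4 equiv), THF, 0 °C; then 2 (1 equiv), 0 °C → rt; 1 M HCl
Reagents that add atoms: none
Why: Claisen-type aroylation of a beta-diketone dianion takes place at the terminal, more basic carbon and should give the 1,3,5-triketone, the second equivalent of dianion taking up the proton of the more acidic product.

Step 2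
Reactants: 4 1-[4-(benzyloxy)phenyl]hexane-1,3,5-trione
Product: 5 2-[4-(benzyloxy)phenyl]-6-methyl-4H-pyran-4-one
Conditions: p-TsOH·H2O (10 mol %), toluene, reflux, Dean–Stark
Reagents that add atoms: none
Why: Acid-catalysed cyclodehydration of a 1,3,5-triketone (enol oxygen onto the terminal carbonyl, loss of water) is the standard entry to 2,6-disubstituted 4-pyranones, both directions of closure give the same ring C, and the benzyl aryl ether should tolerate catalytic sulfonic acid.

Step 3
Reactants: 5 2-[4-(benzyloxy)phenyl]-6-methyl-4H-pyran-4-one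
Product: 7 2-{6-[4-(benzyloxy)phenyl]-4-oxo-4H-pyran-2-yl}acetic acid, via lithiated methylpyranone 6 (not isolated)
Conditions: LiN(SiMe3)2 (1.1 equiv), THF, −78 °C; excess dry CO2, −78 → −20 °C; cold 1 M HCl to pH 2, extraction below 10 °C
Reagents that add atoms: carbon dioxide, O=C=O
Why: The ring methyl group is vinylogously alpha to the pyranone carbonyl and is removed cleanly by lithium amide bases at low temperature, and the extended enolate is carboxylated at its exocyclic carbon (lateral lithiation–carboxylation).

Step 4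
Reactants: 8 methyl 3-iodo-4-methoxybenzoate; 9 tert-butyl methyl malonate
Product: 10 1-tert-butyl 3-methyl 2-[2-methoxy-5-(methoxycarbonyl)phenyl]propanedioate
Conditions: CuI (10 mol %), 2-picolinic acid (20 mol %), Cs2CO3 (3 equiv), dioxane, 50 °C
Reagents that add atoms: none
Why: Copper-catalysed Hurtley-type C-arylation of a malonate with an aryl iodide runs under mild anhydrous carbonate conditions that should leave all three ester groups intact, the ortho-methoxy group slowing but not blocking the coupling.

Step 5
Reactants: 10 1-tert-butyl 3-methyl 2-[2-methoxy-5-(methoxycarbonyl)phenyl]propanedioate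
Product: 11 3-methoxy-2-[2-methoxy-5-(methoxycarbonyl)phenyl]-3-oxopropanoic acid
Conditions: CF3CO2H/CH2Cl2 (1:3), 0 °C → rt; evaporation below 25 °C, used at once
Reagents that add atoms: none
Why: Acidolysis of the tert-butyl ester (loss of isobutene) is orthogonal to the two methyl esters and should give the malonic half-ester without exposing the enolisable arylmalonate to hydroxide.

Step 6
Reactants: 7 2-{6-[4-(benzyloxy)phenyl]-4-oxo-4H-pyran-2-yl}acetic acid; 11 3-methoxy-2-[2-methoxy-5-(methoxycarbonyl)phenyl]-3-oxopropanoic acid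
Product: 14 methyl 3-{4-[6-(4-benzyloxyphenyl)-4-oxo-4H-pyran-2-yl]-1-methoxy-1,3-dioxobutan-2-yl}-4-methoxybenzoate, via acyl imidazolide 12 (not isolated), via acylmalonic half-acid 13 (not isolated)
Conditions: 7, 1,1'-carbonyldiimidazole (1.1 equiv), THF, 0 °C → rt; separately 11, MgCl2 (1.2 equiv), Et3N (2.5 equiv), THF/MeCN, 0 °C → rt; combine, rt, 16 h; 1 M HCl, 0 °C
Reagents that add atoms: none
Why: In this Masamune–Brooks-type decarboxylative Claisen condensation the magnesium enolate of the malonic half-ester is C-acylated by the acyl imidazolide under nearly neutral conditions and the acylmalonic acid loses CO2 on acidification, so the alpha-aryl beta-keto ester should form without a strongly basic ester enolate that would only deprotonate the acidic pyranylacetyl donor.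

Step 7
Reactants: 14 methyl 3-{4-[6-(4-benzyloxyphenyl)-4-oxo-4H-pyran-2-yl]-1-methoxy-1,3-dioxobutan-2-yl}-4-methoxybenzoate
Product: 15 methyl 3-{2-[4-(benzyloxy)phenyl]-5,7-dihydroxy-4-oxo-4H-chromen-6-yl}-4-methoxybenzoate
Conditions: NaOMe (4 equiv), MeOH/THF, 0 → 50 °C; then 1 M HCl to pH 3
Reagents that add atoms: none
Why: Proposed new method: methoxide takes the most acidic proton (C6–H of the beta-keto ester) and, reversibly, a C8–H, giving the extended dienolate C8=C8a–C4a=C4–O(−) of the pyranone, whose alpha carbon C4a adds to the C5 ester carbonyl; methoxide leaves, and loss of the doubly activated C4a–H with enolisation of the C5 and C7 carbonyls should deliver ring A as its phenoxide, the irreversible event that pulls the preceding equilibria forward. The closest known reaction type is the biomimetic Claisen (Dieckmann) cyclisation of open-chain 3,5,7-triketo esters to acylphloroglucinols; closure onto an intact 4-pyranone, through the alpha terminus of its dienolate, has not been shown. Ring A closes in the 6-exo-trig mode (C4a onto the ester C=O) and no stereocentre is formed, since the labile C6 centre of 14 becomes an aromatic carbon and the crowded biaryl axis appears only on aromatisation. The step needs C-acylation at C4a to beat aldol, lactone and ring-opening paths: the C4 carbonyl is a vinylogous ester and a poor aldol acceptor, the oxygen on C8a is tied up as O1 so no lactone can form, C8 could only close a four-membered ring, and the anionic substrate should resist conjugate attack of methoxide on ring C. Because the O1–C8a bond is never broken the aryl-bearing carbon can only become C6, and methanolic methoxide makes ester exchange at the two methyl esters degenerate.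

Step 8
Reactants: 15 methyl 3-{2-[4-(benzyloxy)phenyl]-5,7-dihydroxy-4-oxo-4H-chromen-6-yl}-4-methoxybenzoate
Product: 16 methyl 3-[5,7-dihydroxy-2-(4-hydroxyphenyl)-4-oxo-4H-chromen-6-yl]-4-methoxybenzoate
Conditions: H2 (1 atm), 10% Pd/C, THF/MeOH, rt, stopped when 15 is consumed
Reagents that add atoms: none
Why: Catalytic hydrogenolysis should cleave the benzyl aryl ether selectively, the C2–C3 double bond of the flavone (part of a vinylogous ester), the methyl esters and the aryl methyl ether being inert at 1 atm and room temperature.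

**Compound list**
1 | acetylacetone (pentane-2,4-dione) | CC(=O)CC(C)=O | starting material
2 | methyl 4-(benzyloxy)benzoate | COC(=O)c1ccc(OCc2ccccc2)cc1 | starting material
3 | acetylacetone dilithium dianion (not isolated) | [Li+].[Li+].[CH2-]C(=O)C=C(C)[O-] | intermediate
4 | 1-[4-(benzyloxy)phenyl]hexane-1,3,5-trione | CC(=O)CC(=O)CC(=O)c1ccc(OCc2ccccc2)cc1 | intermediate
5 | 2-[4-(benzyloxy)phenyl]-6-methyl-4H-pyran-4-one | Cc1cc(=O)cc(-c2ccc(OCc3ccccc3)cc2)o1 | intermediate
6 | lithiated methylpyranone, 2-[4-(benzyloxy)phenyl]-6-(lithiomethyl)-4H-pyran-4-one (not isolated) | [Li]Cc1cc(=O)cc(-c2ccc(OCc3ccccc3)cc2)o1 | intermediate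
7 | 2-{6-[4-(benzyloxy)phenyl]-4-oxo-4H-pyran-2-yl}acetic acid | OC(=O)Cc1cc(=O)cc(-c2ccc(OCc3ccccc3)cc2)o1 | intermediate
8 | methyl 3-iodo-4-methoxybenzoate | COC(=O)c1ccc(OC)c(I)c1 | starting material
9 | tert-butyl methyl malonate | COC(=O)CC(=O)OC(C)(C)C | starting material
10 | 1-tert-butyl 3-methyl 2-[2-methoxy-5-(methoxycarbonyl)phenyl]propanedioate (racemic) | COC(=O)C(C(=O)OC(C)(C)C)c1cc(C(=O)OC)ccc1OC | intermediate
11 | 3-methoxy-2-[2-methoxy-5-(methoxycarbonyl)phenyl]-3-oxopropanoic acid (racemic) | COC(=O)C(C(=O)O)c1cc(C(=O)OC)ccc1OC | intermediate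
12 | acyl imidazolide of 7, 2-[4-(benzyloxy)phenyl]-6-[2-(imidazol-1-yl)-2-oxoethyl]-4H-pyran-4-one (not isolated) | O=C(Cc1cc(=O)cc(-c2ccc(OCc3ccccc3)cc2)o1)n1ccnc1 | intermediate
13 | acylmalonic half-acid, 2-(methoxycarbonyl)-2-[2-methoxy-5-(methoxycarbonyl)phenyl]-3-oxo-4-{6-[4-(benzyloxy)phenyl]-4-oxo-4H-pyran-2-yl}butanoic acid (racemic, not isolated) | COC(=O)C(C(=O)O)(C(=O)Cc1cc(=O)cc(-c2ccc(OCc3ccccc3)cc2)o1)c1cc(C(=O)OC)ccc1OC | intermediate
14 | methyl 3-{4-[6-(4-benzyloxyphenyl)-4-oxo-4H-pyran-2-yl]-1-methoxy-1,3-dioxobutan-2-yl}-4-methoxybenzoate (racemic, enolised) | COC(=O)C(C(=O)Cc1cc(=O)cc(-c2ccc(OCc3ccccc3)cc2)o1)c1cc(C(=O)OC)ccc1OC | intermediate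
15 | methyl 3-{2-[4-(benzyloxy)phenyl]-5,7-dihydroxy-4-oxo-4H-chromen-6-yl}-4-methoxybenzoate | COC(=O)c1ccc(OC)c(-c2c(O)cc3oc(-c4ccc(OCc5ccccc5)cc4)cc(=O)c3c2O)c1 | intermediate
16 | methyl 3-[5,7-dihydroxy-2-(4-hydroxyphenyl)-4-oxo-4H-chromen-6-yl]-4-methoxybenzoate | COC(=O)c1ccc(OC)c(-c2c(O)cc3oc(-c4ccc(O)cc4)cc(=O)c3c2O)c1 | target

**Count**
Total steps: 8. Longest linear sequence: 6 steps (steps 1, 2, 3, 6, 7, 8, from acetylacetone); the ring D branch (steps 4 and 5) joins at step 6.

**Steps most likely to fail**

Step 7 (key step). The closure may lose to addition of methoxide to ring C with ring opening, to retro-Claisen cleavage of the beta-keto ester, or the stabilised enolate may simply not acylate C4a. The fallback gives up building ring A and attaches ring D to a ready-made flavone by Suzuki–Miyaura coupling. It sets out from 8 and rejoins the route at the target 16.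
- 8 is borylated (bis(pinacolato)diboron, PdCl2(dppf), KOAc, dioxane, 80 °C) to methyl 4-methoxy-3-(4,4,5,5-tetramethyl-1,3,2-dioxaborolan-2-yl)benzoate F1.
- Purchased apigenin F2 is benzylated at the two non-chelated phenols (benzyl bromide, K2CO3, DMF, rt) to 7,4'-di-O-benzylapigenin F3.
- F3 is iodinated ortho to the free, chelated 5-hydroxyl (benzyltrimethylammonium dichloroiodate, CaCO3, CH2Cl2/MeOH, rt) to 6-iodo-7,4'-di-O-benzylapigenin F4.
- F4 and F1 are coupled (Pd(OAc)2, SPhos, K3PO4, toluene/H2O, 90 °C) to methyl 3-{7-(benzyloxy)-2-[4-(benzyloxy)phenyl]-5-hydroxy-4-oxo-4H-chromen-6-yl}-4-methoxybenzoate F5.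
- Hydrogenolysis of both benzyl ethers under the conditions of step 8 should give 16.

Step 6. Proton transfer from the acidic CH2 of the acyl imidazolide (ketene formation, self-condensation) or decarboxylation of the half-ester before C-acylation may outrun the hindered C–C bond formation. The fallback assembles the chain first and brings in ring D afterwards by C-arylation; it sets out from 7 and 8 and returns at 14.
- 7 is condensed with Meldrum's acid (DCC, DMAP, CH2Cl2, 0 °C) to 5-{2-[6-(4-benzyloxyphenyl)-4-oxo-4H-pyran-2-yl]acetyl}-2,2-dimethyl-1,3-dioxane-4,6-dione F6.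
- Methanolysis of F6 (MeOH/toluene, 70 °C) gives methyl 4-{6-[4-(benzyloxy)phenyl]-4-oxo-4H-pyran-2-yl}-3-oxobutanoate F7.
- F7 is arylated with 8 at C6, its most acidic carbon, under copper catalysis (CuI, L-proline, Cs2CO3, DMSO, 40 °C) to give 14.

Step 3. Proton transfer between 6 and the product carboxylate may lead to double carboxylation, and the vinylogous beta-keto acid may lose CO2 during acidic work-up and isolation. The fallback stores the C1 unit as an ester; it sets out from 5 and returns at 7.
- 5 is deprotonated with LiN(SiMe3)2 (2.1 equiv, THF, −78 °C) and the anion 6 is trapped with di-tert-butyl dicarbonate to give tert-butyl 2-{6-[4-(benzyloxy)phenyl]-4-oxo-4H-pyran-2-yl}acetate F8, which should be stable to chromatography.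
- F8 is cleaved with CF3CO2H/CH2Cl2 at 0 °C immediately before step 6, and the acid 7 is used without purification.

**Further compounds**
F1 | step 7 | methyl 4-methoxy-3-(4,4,5,5-tetramethyl-1,3,2-dioxaborolan-2-yl)benzoate | COC(=O)c1ccc(OC)c(B2OC(C)(C)C(C)(C)O2)c1
F2 | step 7 | apigenin (purchased for the fallback) | O=c1cc(-c2ccc(O)cc2)oc2cc(O)cc(O)c12
F3 | step 7 | 7,4'-di-O-benzylapigenin | O=c1cc(-c2ccc(OCc3ccccc3)cc2)oc2cc(OCc3ccccc3)cc(O)c12
F4 | step 7 | 6-iodo-7,4'-di-O-benzylapigenin | O=c1cc(-c2ccc(OCc3ccccc3)cc2)oc2cc(OCc3ccccc3)c(I)c(O)c12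
F5 | step 7 | methyl 3-{7-(benzyloxy)-2-[4-(benzyloxy)phenyl]-5-hydroxy-4-oxo-4H-chromen-6-yl}-4-methoxybenzoate | COC(=O)c1ccc(OC)c(-c2c(OCc3ccccc3)cc3oc(-c4ccc(OCc5ccccc5)cc4)cc(=O)c3c2O)c1
F6 | step 6 | 5-{2-[6-(4-benzyloxyphenyl)-4-oxo-4H-pyran-2-yl]acetyl}-2,2-dimethyl-1,3-dioxane-4,6-dione | CC1(C)OC(=O)C(C(=O)Cc2cc(=O)cc(-c3ccc(OCc4ccccc4)cc3)o2)C(=O)O1
F7 | step 6 | methyl 4-{6-[4-(benzyloxy)phenyl]-4-oxo-4H-pyran-2-yl}-3-oxobutanoate | COC(=O)CC(=O)Cc1cc(=O)cc(-c2ccc(OCc3ccccc3)cc2)o1
F8 | step 3 | tert-butyl 2-{6-[4-(benzyloxy)phenyl]-4-oxo-4H-pyran-2-yl}acetate | CC(C)(C)OC(=O)Cc1cc(=O)cc(-c2ccc(OCc3ccccc3)cc2)o1
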